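## Analysis of the target

- Locants: target 45 is an ester of two related halves. The lactone half is a cis-fused cyclohexane/oxepinone: ring A is C1–C6, and ring B is C5–C7(=O)–O–C8H2–C9(CO2H)=C10H–C6. Its C13H2–O on C4 is acylated by an (E)-2-(hydroxymethyl)acrylic acid whose β-carbon carries a cyclohexene C1′–C6′ (C2′=C3′ with CH2OH on C3′, isopropyl on C6′).
- Ring A holds four contiguous stereocentres. The isopropyl group on C1 (S) is trans to C10 on C6 (R); C7 on C5 (S) is cis to C10; on the quaternary C4 (R) the hydroxyl is cis and C13 trans to C7. The acyl half has two stereocentres, C1′ and C6′ (both S), with the side chain trans to the isopropyl group.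
- Both halves contain the unit ring–CH=C(CH2O–)(CO2–) with the ring cis to CH2O. In the lactone half the CH2O closes ring B onto C7; in the acyl half the carboxyl makes the linking ester.
- Sensitive features are: the allylic lactone C8–O of a 2-(acyloxymethyl)acrylate (open to allylic displacement and to palladium); the epimerisable C5–H, whose carboxyl is axial in the chair with equatorial isopropyl; the doubly allylic C1′–H; and a free acid beside three esters, so the last deprotection cannot be a hydrolysis.
- The hard part is the pair C4/C5: a fully substituted, oxygen-bearing carbon next to a carboxyl-bearing carbon, both flanked by further stereocentres. Neither enolate chemistry at C5 nor addition to a C4 ketone is reliably face-selective there.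
- The strategy rests on one observation. With a C2=C3 alkene in ring A, C7–C5–C4–C3=C2 is a γ,δ-unsaturated acid, so C4–C5 is the bond a [3,3] shift makes. If C7, C5, C6, C1 and C2 are first tied in a δ-lactone (C7–O–C2), that shift closes ring A and fixes C4 and C5 together.

## Retrosynthetic reasoning

**45 ⇐ 44 ⇐ 31 + 42.** The last skeletal bond is the C13–O ester. It is cut there because both halves are then complete, and the union is the acylation of a primary alcohol next to a tertiary one that needs no protection. All protecting groups left in 44 (two silyl ethers and a trimethylsilylethyl ester on the C9 carboxyl) fall to fluoride. Hydrolysis is excluded by the three esters, and palladium-labile esters are excluded by the allylic lactone.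

**31 ⇐ 30 ⇐ 29 ⇐ 27 ⇐ 26 ⇐ 20 + 25.** Ring B is opened first at the lactone bond C7–O–C8 and then at the alkene C9=C10. Phosphonate 25 brings C8, C9 and the protected carboxyl in one olefination of the C10 aldehyde of 20. That olefination has to place C6 cis to C8, which is the normal outcome for an α-substituted phosphonoacetate. The reverse order (ester first, olefination second) is not used because a phosphonate carbanion β to an acyloxy group eliminates. The ether on O4 and the silyl ether on O13 stay until ring B is closed, so that C7 can acylate only one hydroxyl; they are then removed via 30 to give 31.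

**20 ⇐ 19 ⇐ 18.** C10 is carried through the key step as a dimethyl acetal, not as a silyl ether. A free C10 hydroxyl cis to the C7 acid would close a γ-lactone and block the oxidation, whereas acetal hydrolysis gives the aldehyde level directly. The ring alkene left by the rearrangement is reduced in 18, before any acrylate exists.

**18 ⇐ 15 (key disconnection).** The C4–C5 bond is cut and the C2–O bond re-formed, which turns the cyclohexene acid into δ-lactone 15 with an (E)-enol ether arm on C2. Forward, the lactone silyl ketene acetal must rearrange through the only transition state its bicyclic constraint allows. The C2 configuration then sets C5, and the enol ether geometry sets C4.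

**15 ⇐ 14 ⇐ 13 ⇐ 12 ⇐ 8 + 10 (10 ⇐ 9).** The lactone is opened to hydroxy ester 14. The C2 carbinol comes from ketone 13 by a catalyst-controlled reduction. The enol ether of 13 comes from ynone 12 by conjugate addition of the protecting alcohol, which gives the isomer with oxygen trans to the carbonyl, the one the rearrangement needs. Ynone 12 is cut at C2–C3 into N-methoxy-N-methylamide 8 and alkyne 10, the silyl ether of propargyl alcohol 9. The arm is built late because every compound from 13 onward is acid-labile.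

**8 ⇐ 7 ⇐ 6 ⇐ 5 ⇐ 3 + 4 (3 ⇐ 1 + 2).** The C1–C6 bond is cut as an amine-catalysed Michael addition of 3-methylbutanal 4 to alkylidene malonate 3, which sets both stereocentres with the syn relationship that becomes trans on the ring. The second ester of the malonate is only an activating group. It is removed after the aldehyde has been oxidised and converted into the amide (an α-branched aldehyde would not survive the decarboxylation). It is also removed before the ynone is made, because a malonate C–H would add to the ynone. Compound 3 is the condensation product of 1 and 2.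

**42 ⇐ 40 ⇐ 39 ⇐ 38 ⇐ 37 + 25; 37 ⇐ 36 ⇐ 34 ⇐ 33 ⇐ 4 + 32.** The acyl half uses the same phosphonate 25 on aldehyde 37. The C3′ hydroxymethyl group is put in afterwards by cross-coupling at the enol triflate, so that the aldehyde never coexists with an electron-rich ring alkene. Compound 37 comes from enol triflate 36 by cleavage of a vinyl group. Compound 36 comes from (S)-cryptone 34 by conjugate addition trans to the isopropyl group and trapping of the regiodefined enolate. Compound 34 is the aldol condensation product of keto aldehyde 33, made from 4 and methyl vinyl ketone 32 with the catalyst enantiomer opposite to the one used for 5.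

**25 ⇐ 24 ⇐ 23 ⇐ 21 + 22.** The phosphonate is assembled from phosphonoacetic acid 21 and silyl alcohol 22, then hydroxymethylated and silylated.

## Alternatives that were turned down

**Alternative 1:** The C4–C13 bond is cut. C4 goes back to a ketone held in the cis-fused bicyclo[4.2.0]octanone A1, the [2+2] photoadduct of enone 34 with the parent 1,2-diene; its four-membered ring carries C7 (as a methylidene carbon) and C10. Forward, a sulfur ylide transfers CH2 to the ketone of A1 from the face remote from the C5–C7 bond, and the betaine closes to spiro-epoxide A2 (Corey–Chaykovsky reaction).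
- For it: A1 is only one step beyond 34, and the ring fusion fixes C5 and C6 cis without effort. A2 is an electrophile at C13, so the linking ester could be made by carboxylate opening with no protecting group on either oxygen of C4. On step count to a C4-oxygenated intermediate and on economy of protection it is stronger than the chosen route.
- Against it: the C4 configuration rests on a facial preference of an irreversible addition to a cyclohexanone (convex face against the ylide's intrinsic axial preference), not on a stereospecific process. The photocycloaddition must be head-to-head and anti to the isopropyl group. The cyclobutane must later be cut between C7 and C10, with C7 at the acid level and C10 at the aldehyde level, in the presence of the epoxide; no single reliable operation does this.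
- In exchange, the Claisen route gives C4 and C5 from one concerted event decided by two elements that can be verified beforehand, and it delivers C7 as the acid and C10 as a masked aldehyde directly.

**Alternative 2:** Ring B is cut at its alkene C9=C10. Diene A3 (a C6 vinyl group and a 2-(acyloxymethyl)acrylate on the C5 carboxyl) is closed by ring-closing alkene metathesis to oxepinone A4.
- For it: the ester C7–O–C8 is made intermolecularly from a simple allylic partner, and the ring alkene can only be cis. Ring B costs one ring-forming step, where the present route needs olefination, deprotection and lactonisation, and the hindered C7 acid never has to be activated for a medium-ring closure. On the making of ring B it is at least as strong.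
- Against it: the alkene to be formed is trisubstituted, conjugated to an ester and attached to a tertiary ring carbon, the least favourable combination for metathesis. The allylic acyloxy group of the acrylate is a leaving group towards the metal. Above all, the disconnection leaves all four ring-A stereocentres, including C4/C5 and an epoxide, to be made by other means, so it is an end-game device.
- The chosen route spends three steps on ring B but solves C4/C5. A4 itself appears below only as a fallback intermediate.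

**Alternative 3:** The C4–O bond is cut. The tertiary oxygen is taken from the C5 carboxyl itself in acid A5, which has an exocyclic C4=C13 alkene. Buffered iodolactonisation closes the four-membered lactone A6, forming C4–O and C13–I across the alkene.
- For it: the oxygen is delivered intramolecularly, so C4–O must be cis to C7, a certainty equal to that of the sigmatropic shift. The reagents are trivial, and attack at the more substituted alkene carbon is the normal mode.
- Against it: A5 must already contain C5 in the right configuration next to an sp2 carbon, where it is an epimerisable allylic α-carboxyl centre, so the C5 problem is moved and not solved. The β-lactone is strained and loses CO2 or opens at the acyl carbon easily. The C13 iodide is neopentyl and resists the carboxylate displacement the linking ester needs. C7 must then be moved from the four- to the seven-membered lactone without epimerising C5.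
- The Claisen route sets C5 together with C4 from the remote, robust C2 stereocentre, and gives the two oxygens on C4 and C13 already differentiated.

Key step: step 11

## Assumptions

- Assumption 1: 24 and 25 are racemic at the phosphonate carbon, which becomes sp2 in steps 17 and 26.
- Assumption 2: in step 9 the doubly branched C1 substituent is taken as the sterically dominant ketone substituent; the oxazaborolidine enantiomer used is the one that gives the configuration drawn.

## Route

**Part A. Lactone half up to the rearrangement**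

Step 1
Reactants: 1 2,2-dimethoxyacetaldehyde (60 % in water); 2 dimethyl malonate
Product: 3 dimethyl 2-(2,2-dimethoxyethylidene)propanedioate
Conditions: piperidine (10 mol %), AcOH (10 mol %), toluene, reflux, azeotropic removal of water
Reagents that add atoms: none
Why: Knoevenagel condensation of a non-enolisable aldehyde with a malonate; the two esters are identical, so there is no alkene geometry to control.

Step 2
Reactants: 3 dimethyl 2-(2,2-dimethoxyethylidene)propanedioate; 4 3-methylbutanal
Product: 5 dimethyl 2-[(2S,3S)-3-formyl-1,1-dimethoxy-4-methylpentan-2-yl]propanedioate (C1 S, C6 S; isopropyl and dimethoxymethyl syn along C2–C1–C6–C5)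
Conditions: (R)-2-[diphenyl(trimethylsilyloxy)methyl]pyrrolidine (10 mol %), PhCO2H (10 mol %), toluene, 0 °C → rt
Reagents that add atoms: none
Why: Diarylprolinol silyl ether-catalysed Michael addition of an aldehyde to an alkylidene malonate; the (E)-enamine of 4 is attacked on the face remote from the diarylmethyl group through an acyclic synclinal transition state, which should set C1 and C6 syn. The (R)-catalyst is chosen because the (S)-catalyst gives the mirror-image sense in the analogous nitroalkene additions.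

Step 3
Reactants: 5 dimethyl 2-[(2S,3S)-3-formyl-1,1-dimethoxy-4-methylpentan-2-yl]propanedioate
Product: 6 (2S,3S)-3-(dimethoxymethyl)-5-methoxy-4-(methoxycarbonyl)-5-oxo-2-(propan-2-yl)pentanoic acid
Conditions: NaClO2, NaH2PO4, 2-methylbut-2-ene, t-BuOH/H2O, 0 °C → rt
Reagents that add atoms: sodium chlorite, [Na+].[O-]Cl=O
Why: Pinnick oxidation is selective for the aldehyde, does not epimerise the α-stereocentre, and leaves the acetal and malonate intact in the phosphate buffer.

Step 4
Reactants: 6 (2S,3S)-3-(dimethoxymethyl)-5-methoxy-4-(methoxycarbonyl)-5-oxo-2-(propan-2-yl)pentanoic acid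
Product: 7 dimethyl 2-[(2S,3S)-1,1-dimethoxy-3-[methoxy(methyl)carbamoyl]-4-methylpentan-2-yl]propanedioate
Conditions: MeNH(OMe)·HCl, EDC·HCl, HOBt (cat.), N-methylmorpholine, CH2Cl2, 0 °C → rt
Reagents that add atoms: N,O-dimethylhydroxylamine hydrochloride, CNOC.Cl
Why: Carbodiimide/HOBt amide coupling; the N-methoxy-N-methylamide is the acyl donor for the ynone and keeps C2 inert during the decarboxylation.

Step 5
Reactants: 7 dimethyl 2-[(2S,3S)-1,1-dimethoxy-3-[methoxy(methyl)carbamoyl]-4-methylpentan-2-yl]propanedioate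
Product: 8 methyl (3R,4S)-3-(dimethoxymethyl)-4-[methoxy(methyl)carbamoyl]-5-methylhexanoate (C6 is now R by a change of priorities only)
Conditions: LiCl, H2O, DMSO, 130 °C
Reagents that add atoms: none
Why: Krapcho dealkoxycarbonylation (chloride attack at a methyl ester, loss of CO2) removes the activating ester under neutral conditions that spare acetal and amide. It is placed after the aldehyde is gone and before the ynone exists, because a malonate C–H would add to the ynone in step 8.

Step 6
Reactants: 9 prop-2-yn-1-ol (propargyl alcohol)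
Product: 10 tri(propan-2-yl)(prop-2-yn-1-yloxy)silane
Conditions: i-Pr3SiCl, imidazole, CH2Cl2, 0 °C → rt
Reagents that add atoms: chlorotri(propan-2-yl)silane, CC(C)[Si](Cl)(C(C)C)C(C)C
Why: Standard silylation; the bulky silyl ether must survive to step 21.

Step 7
Reactants: 10 tri(propan-2-yl)(prop-2-yn-1-yloxy)silane; 8 methyl (3R,4S)-3-(dimethoxymethyl)-4-[methoxy(methyl)carbamoyl]-5-methylhexanoate
Product: 12 methyl (3R,4S)-3-(dimethoxymethyl)-5-oxo-4-(propan-2-yl)-8-{[tri(propan-2-yl)silyl]oxy}oct-6-ynoate, via lithium acetylide 11 (not isolated)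
Conditions: 10, n-BuLi, THF, −78 °C; then 8, −78 → −40 °C; aq. NH4Cl
Reagents that add atoms: none
Why: Acylation of a lithium acetylide by an N-methoxy-N-methylamide through the chelated tetrahedral adduct, which collapses only on work-up, so no over-addition occurs. Methyl esters need a Lewis acid to react with lithium acetylides at this temperature, so the C7 ester should be spared.

Step 8
Reactants: 12 methyl (3R,4S)-3-(dimethoxymethyl)-5-oxo-4-(propan-2-yl)-8-{[tri(propan-2-yl)silyl]oxy}oct-6-ynoate
Product: 13 methyl (3R,4S,6E)-3-(dimethoxymethyl)-7-[(4-methoxyphenyl)methoxy]-5-oxo-4-(propan-2-yl)-8-{[tri(propan-2-yl)silyl]oxy}oct-6-enoate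
Conditions: 4-MeOC6H4CH2OH, PMe3 (20 mol %), CH2Cl2, 0 °C → rt
Reagents that add atoms: (4-methoxyphenyl)methanol, COc1ccc(CO)cc1
Why: Trialkylphosphine-catalysed conjugate addition of an alcohol to an ynone (the phosphine adds at the β-carbon and the alkoxide replaces it by addition–elimination). It gives the thermodynamically preferred β-alkoxy enone with oxygen trans to the carbonyl, which is the (E) geometry the key step needs.

Step 9
Reactants: 13 methyl (3R,4S,6E)-3-(dimethoxymethyl)-7-[(4-methoxyphenyl)methoxy]-5-oxo-4-(propan-2-yl)-8-{[tri(propan-2-yl)silyl]oxy}oct-6-enoate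
Product: 14 methyl (3R,4S,5R,6E)-3-(dimethoxymethyl)-5-hydroxy-7-[(4-methoxyphenyl)methoxy]-4-(propan-2-yl)-8-{[tri(propan-2-yl)silyl]oxy}oct-6-enoate
Conditions: 1-methyl-3,3-diphenyltetrahydro-1H,3H-pyrrolo[1,2-c][1,3,2]oxazaborole (0.2 equiv, the enantiomer that delivers the (5R) product), catecholborane, toluene, −78 → −40 °C; aq. NaHCO3
Reagents that add atoms: none
Why: Corey–Bakshi–Shibata reduction of an enone with catecholborane, which does not hydroborate the enol ether. C1 carries two branched substituents and gives no useful intrinsic bias, so the catalyst should decide the face; the C1 side is taken as the large group, and the catalyst enantiomer is chosen to give the (5R)-carbinol.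

Step 10
Reactants: 14 methyl (3R,4S,5R,6E)-3-(dimethoxymethyl)-5-hydroxy-7-[(4-methoxyphenyl)methoxy]-4-(propan-2-yl)-8-{[tri(propan-2-yl)silyl]oxy}oct-6-enoate
Product: 15 (4R,5S,6R)-4-(dimethoxymethyl)-6-[(1E)-2-[(4-methoxyphenyl)methoxy]-3-{[tri(propan-2-yl)silyl]oxy}prop-1-en-1-yl]-5-(propan-2-yl)oxan-2-one (δ-lactone; arm on C2 cis to the C1 isopropyl and trans to the C6 dimethoxymethyl)
Conditions: LiN(SiMe3)2, THF, −40 → 0 °C; aq. NaHCO3; chromatography on Et3N-deactivated silica
Reagents that add atoms: none
Why: Intramolecular transesterification of the lithium alkoxide onto the methyl ester closes the six-membered lactone. Basic aprotic conditions are used because the allylic C2–O bond next to the enol ether ionises under acid.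

Step 11
Reactants: 15 (4R,5S,6R)-4-(dimethoxymethyl)-6-[(1E)-2-[(4-methoxyphenyl)methoxy]-3-{[tri(propan-2-yl)silyl]oxy}prop-1-en-1-yl]-5-(propan-2-yl)oxan-2-one
Product: 18 (1S,2R,5R,6S)-6-(dimethoxymethyl)-2-[(4-methoxyphenyl)methoxy]-5-(propan-2-yl)-2-({[tri(propan-2-yl)silyl]oxy}methyl)cyclohex-3-ene-1-carboxylic acid, via silyl ketene acetal 16 (not isolated), via trimethylsilyl ester 17 (not isolated)
Conditions: LiN(i-Pr)2, Me3SiCl/Et3N, THF, −78 °C → rt, then 50 °C; H2O/NaH2PO4
Reagents that add atoms: none
Why: LiN(i-Pr)2 removes a C5 proton (the only enolisable position) and Me3SiCl traps the enolate as the endocyclic silyl ketene acetal 16, in which C5=C7–O–C2–C3=C4 is a 1,5-diene that undergoes a concerted suprafacial [3,3] shift (Ireland–Claisen rearrangement). The closest known reaction types are the rearrangement of alkenyl lactone silyl ketene acetals to cycloalkenecarboxylic acids and the ester-enolate Claisen rearrangement of glycal esters, where the new C–C bond is also made to an enol ether carbon. Ring A (C5, C6, C1, C2, C3, C4) closes by this transannular shift as the O–C2 bond breaks, so the six-membered lactone is exchanged for a six-membered carbocycle and C7 is released as silyl ester 17, hydrolysed on work-up. Because C5 and C2 are also joined through C6–C1, the six-atom array is part of a bicyclo[2.2.2]octane-like transition state and can only be a boat. C5 is controlled by C2: the axial arm lies on the face opposite the C6 substituent and bonds to C5 from that face, which leaves C7 cis to the C6 substituent. C4 is controlled by the enol ether geometry: in the boat the substituent trans to C2 (the ether oxygen) ends cis to C7 and the cis substituent (C13) trans to it. The step needs the arm axial, which the ground-state half-chair provides because isopropyl and dimethoxymethyl are then both equatorial, and it needs configurationally pure C2 and (E)-alkene, since the shift transfers both without correction.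

**Part B. From the rearranged acid to the diol of the lactone half**

Step 12
Reactants: 18 (1S,2R,5R,6S)-6-(dimethoxymethyl)-2-[(4-methoxyphenyl)methoxy]-5-(propan-2-yl)-2-({[tri(propan-2-yl)silyl]oxy}methyl)cyclohex-3-ene-1-carboxylic acid
Product: 19 (1S,2R,5S,6S)-6-(dimethoxymethyl)-2-[(4-methoxyphenyl)methoxy]-5-(propan-2-yl)-2-({[tri(propan-2-yl)silyl]oxy}methyl)cyclohexane-1-carboxylic acid
Conditions: 4-MeC6H4SO2NHNH2, NaOAc, DME/H2O, 85 °C (repeated charges)
Reagents that add atoms: none
Why: Diimide generated from the sulfonyl hydrazide transfers H2 to the cis-disubstituted ring alkene without touching the benzylic ether, which catalytic hydrogenation would endanger. No stereocentre is formed (C1 becomes S by priority change only).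

Step 13
Reactants: 19 (1S,2R,5S,6S)-6-(dimethoxymethyl)-2-[(4-methoxyphenyl)methoxy]-5-(propan-2-yl)-2-({[tri(propan-2-yl)silyl]oxy}methyl)cyclohexane-1-carboxylic acid
Product: 20 (1S,2R,5S,6S)-6-formyl-2-[(4-methoxyphenyl)methoxy]-5-(propan-2-yl)-2-({[tri(propan-2-yl)silyl]oxy}methyl)cyclohexane-1-carboxylic acid (may exist partly as its ring-closed hydroxy-lactone tautomer)
Conditions: AcOH/THF/H2O (3:1:1), 45 °C
Reagents that add atoms: water, O
Why: Mild acetal hydrolysis brings C10 to the aldehyde level without ever exposing a C10 alcohol cis to the C7 acid, which would close a γ-lactone. C6 should keep its configuration because the equatorial formyl group trans to isopropyl is the stable epimer.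

Step 14
Reactants: 21 2-(diethoxyphosphoryl)acetic acid; 22 2-(trimethylsilyl)ethanol
Product: 23 2-(trimethylsilyl)ethyl 2-(diethoxyphosphoryl)acetate
Conditions: DCC, DMAP (cat.), CH2Cl2, 0 °C → rt
Reagents that add atoms: none
Why: Steglich esterification; the trimethylsilylethyl ester is the fluoride-labile mask for the C9 carboxyl.

Step 15
Reactants: 23 2-(trimethylsilyl)ethyl 2-(diethoxyphosphoryl)acetate
Product: 24 2-(trimethylsilyl)ethyl 2-(diethoxyphosphoryl)-3-hydroxypropanoate (racemic)
Conditions: (CH2O)n, piperidine (cat.), i-PrOH, 70 °C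
Reagents that add atoms: paraformaldehyde (as formaldehyde), C=O
Why: Base-catalysed hydroxymethylation of a phosphonoacetate (aldol addition to formaldehyde), the first stage of the known route to 2-phosphonoacrylates, stopped at the alcohol.

Step 16
Reactants: 24 2-(trimethylsilyl)ethyl 2-(diethoxyphosphoryl)-3-hydroxypropanoate
Product: 25 2-(trimethylsilyl)ethyl 3-{[tert-butyl(dimethyl)silyl]oxy}-2-(diethoxyphosphoryl)propanoate (racemic)
Conditions: t-BuMe2SiCl, imidazole, CH2Cl2, rt
Reagents that add atoms: tert-butyl(chloro)dimethylsilane, CC(C)(C)[Si](C)(C)Cl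
Why: Silylation of the primary alcohol under conditions too weakly basic to cause β-elimination of the phosphonate.

Step 17
Reactants: 20 (1S,2R,5S,6S)-6-formyl-2-[(4-methoxyphenyl)methoxy]-5-(propan-2-yl)-2-({[tri(propan-2-yl)silyl]oxy}methyl)cyclohexane-1-carboxylic acid; 25 2-(trimethylsilyl)ethyl 3-{[tert-butyl(dimethyl)silyl]oxy}-2-(diethoxyphosphoryl)propanoate
Product: 26 (1S,2R,5S,6R)-6-[(1E)-3-{[tert-butyl(dimethyl)silyl]oxy}-2-{[2-(trimethylsilyl)ethoxy]carbonyl}prop-1-en-1-yl]-2-[(4-methoxyphenyl)methoxy]-5-(propan-2-yl)-2-({[tri(propan-2-yl)silyl]oxy}methyl)cyclohexane-1-carboxylic acid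
Conditions: 25, LiCl, DBU (3 equiv), MeCN, 0 °C → rt
Reagents that add atoms: none
Why: Horner–Wadsworth–Emmons olefination under mild LiCl/amine conditions, with the acid carried as its carboxylate, which also opens any lactol form. An α-substituted phosphonoacetate with an α-branched aldehyde should give mainly the (E)-alkenoate with C6 cis to the CH2O group, as ring B requires.

Step 18
Reactants: 26 (1S,2R,5S,6R)-6-[(1E)-3-{[tert-butyl(dimethyl)silyl]oxy}-2-{[2-(trimethylsilyl)ethoxy]carbonyl}prop-1-en-1-yl]-2-[(4-methoxyphenyl)methoxy]-5-(propan-2-yl)-2-({[tri(propan-2-yl)silyl]oxy}methyl)cyclohexane-1-carboxylic acid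
Product: 27 (1S,2R,5S,6R)-6-[(1E)-3-hydroxy-2-{[2-(trimethylsilyl)ethoxy]carbonyl}prop-1-en-1-yl]-2-[(4-methoxyphenyl)methoxy]-5-(propan-2-yl)-2-({[tri(propan-2-yl)silyl]oxy}methyl)cyclohexane-1-carboxylic acid
Conditions: HF·pyridine, pyridine, THF, 0 °C
Reagents that add atoms: none
Why: Buffered HF cleaves the unhindered allylic silyl ether much faster than the neopentyl triisopropylsilyl ether; the trimethylsilylethyl ester and the benzylic ether are stable to it.

Step 19
Reactants: 27 (1S,2R,5S,6R)-6-[(1E)-3-hydroxy-2-{[2-(trimethylsilyl)ethoxy]carbonyl}prop-1-en-1-yl]-2-[(4-methoxyphenyl)methoxy]-5-(propan-2-yl)-2-({[tri(propan-2-yl)silyl]oxy}methyl)cyclohexane-1-carboxylic acid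
Product: 29 2-(trimethylsilyl)ethyl (5aR,6S,9R,9aS)-9-[(4-methoxyphenyl)methoxy]-1-oxo-6-(propan-2-yl)-9-({[tri(propan-2-yl)silyl]oxy}methyl)-1,3,5a,6,7,8,9,9a-octahydro-2-benzoxepine-4-carboxylate, via mixed anhydride 28 (not isolated)
Conditions: 2-methyl-6-nitrobenzoic anhydride, DMAP (cat.), Et3N, CH2Cl2 (2 mM, slow addition), rt
Reagents that add atoms: none
Why: Mixed-anhydride (Shiina) lactonisation at high dilution: acyl transfer from 28 to the only free hydroxyl, the allylic C8–OH held near C7 by the alkene geometry, closes the seven-membered ring B. O4 is still etherified, so no β-lactone can form.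

Step 20
Reactants: 29 2-(trimethylsilyl)ethyl (5aR,6S,9R,9aS)-9-[(4-methoxyphenyl)methoxy]-1-oxo-6-(propan-2-yl)-9-({[tri(propan-2-yl)silyl]oxy}methyl)-1,3,5a,6,7,8,9,9a-octahydro-2-benzoxepine-4-carboxylate
Product: 30 2-(trimethylsilyl)ethyl (5aR,6S,9R,9aS)-9-hydroxy-1-oxo-6-(propan-2-yl)-9-({[tri(propan-2-yl)silyl]oxy}methyl)-1,3,5a,6,7,8,9,9a-octahydro-2-benzoxepine-4-carboxylate
Conditions: DDQ, CH2Cl2/pH 7 buffer, 0 °C
Reagents that add atoms: none
Why: Oxidative cleavage of the 4-methoxybenzyl ether by hydride abstraction and hydrolysis of the oxocarbenium ion; the electron-poor acrylate and the lactone are inert to DDQ.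

Step 21
Reactants: 30 2-(trimethylsilyl)ethyl (5aR,6S,9R,9aS)-9-hydroxy-1-oxo-6-(propan-2-yl)-9-({[tri(propan-2-yl)silyl]oxy}methyl)-1,3,5a,6,7,8,9,9a-octahydro-2-benzoxepine-4-carboxylate
Product: 31 2-(trimethylsilyl)ethyl (5aR,6S,9R,9aS)-9-hydroxy-9-(hydroxymethyl)-1-oxo-6-(propan-2-yl)-1,3,5a,6,7,8,9,9a-octahydro-2-benzoxepine-4-carboxylate
Conditions: HF·pyridine, THF, rt
Reagents that add atoms: none
Why: Prolonged HF·pyridine removes the hindered silyl ether while leaving the trimethylsilylethyl ester. The axial C13–OH is anti to the axial C7 carbonyl, so translactonisation to a γ-lactone is not expected.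

**Part C. Acyl half**

Step 22
Reactants: 4 3-methylbutanal; 32 but-3-en-2-one (methyl vinyl ketone)
Product: 33 (2S)-5-oxo-2-(propan-2-yl)hexanal
Conditions: (S)-2-[methoxy(diphenyl)methyl]pyrrolidine (5 mol %), ethyl 3,4-dihydroxybenzoate (20 mol %), neat, 4 °C
Reagents that add atoms: none
Why: Enamine-catalysed Michael addition of an aldehyde to a vinyl ketone. The same facial rule as in step 2 applies, but here the aldehyde carbon becomes the ring carbon next to the stereocentre, so the (S)-catalyst is the one required.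

Step 23
Reactants: 33 (2S)-5-oxo-2-(propan-2-yl)hexanal
Product: 34 (4S)-4-(propan-2-yl)cyclohex-2-en-1-one ((S)-cryptone)
Conditions: LiOH, i-PrOH, rt
Reagents that add atoms: none
Why: Intramolecular aldol condensation of the methyl ketone onto the aldehyde; the stereocentre is γ to the new carbonyl and is not enolised under these mild conditions.

Step 24
Reactants: 34 (4S)-4-(propan-2-yl)cyclohex-2-en-1-one
Product: 36 (3S,4S)-3-ethenyl-4-(propan-2-yl)cyclohex-1-en-1-yl trifluoromethanesulfonate (vinyl trans to isopropyl), via magnesium enolate 35 (not isolated)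
Conditions: CH2=CHMgBr, CuBr·SMe2 (10 mol %), THF, −78 → −40 °C; then N-(5-chloropyridin-2-yl)-1,1,1-trifluoro-N-(trifluoromethylsulfonyl)methanesulfonamide, −78 → 0 °C
Reagents that add atoms: vinylmagnesium bromide, C=C[Mg]Br; N-(5-chloropyridin-2-yl)-1,1,1-trifluoro-N-(trifluoromethylsulfonyl)methanesulfonamide, FC(F)(F)S(=O)(=O)N(c1ccc(Cl)cn1)S(=O)(=O)C(F)(F)F
Why: Copper-catalysed conjugate addition to a 4-substituted cyclohexenone occurs anti to the C4 substituent and sets C1′ trans to the isopropyl group. The enolate is formed regiospecifically towards the new stereocentre and is trapped as the triflate, which fixes the C2′=C3′ alkene.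

Step 25
Reactants: 36 (3S,4S)-3-ethenyl-4-(propan-2-yl)cyclohex-1-en-1-yl trifluoromethanesulfonate
Product: 37 (3S,4S)-3-formyl-4-(propan-2-yl)cyclohex-1-en-1-yl trifluoromethanesulfonate
Conditions: O3, CH2Cl2/MeOH, −78 °C (indicator end-point); then Me2S
Reagents that add atoms: ozone, [O-][O+]=O
Why: Ozonolysis is selective for the vinyl group because the enol triflate alkene is strongly deactivated towards the electrophilic oxidant. The trans aldehyde is the stable epimer.

Step 26
Reactants: 37 (3S,4S)-3-formyl-4-(propan-2-yl)cyclohex-1-en-1-yl trifluoromethanesulfonate; 25 2-(trimethylsilyl)ethyl 3-{[tert-butyl(dimethyl)silyl]oxy}-2-(diethoxyphosphoryl)propanoate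
Product: 38 2-(trimethylsilyl)ethyl (2E)-2-({[tert-butyl(dimethyl)silyl]oxy}methyl)-3-[(1R,6S)-6-(propan-2-yl)-3-{[(trifluoromethyl)sulfonyl]oxy}cyclohex-2-en-1-yl]prop-2-enoate (C1′ is R by priority change only)
Conditions: 25, LiCl, DBU, MeCN, 0 °C
Reagents that add atoms: none
Why: Horner–Wadsworth–Emmons olefination under mild LiCl/amine conditions suited to an α-stereogenic β,γ-unsaturated aldehyde; the (E)-alkenoate with the ring cis to CH2O should predominate.

Step 27
Reactants: 38 2-(trimethylsilyl)ethyl (2E)-2-({[tert-butyl(dimethyl)silyl]oxy}methyl)-3-[(1R,6S)-6-(propan-2-yl)-3-{[(trifluoromethyl)sulfonyl]oxy}cyclohex-2-en-1-yl]prop-2-enoate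
Product: 39 2-(trimethylsilyl)ethyl (2E)-2-({[tert-butyl(dimethyl)silyl]oxy}methyl)-3-[(1S,6S)-3-(hydroxymethyl)-6-(propan-2-yl)cyclohex-2-en-1-yl]prop-2-enoate
Conditions: Bu3SnCH2OH, Pd(PPh3)4 (5 mol %), LiCl, 1,4-dioxane, 90 °C
Reagents that add atoms: (tributylstannyl)methanol, CCCC[Sn](CCCC)(CCCC)CO
Why: Stille coupling: zerovalent palladium inserts into the enol triflate, LiCl assists transmetalation, and the hydroxymethyl group is transferred from tin. The molecule has no allylic leaving group that the catalyst could ionise.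

Step 28
Reactants: 39 2-(trimethylsilyl)ethyl (2E)-2-({[tert-butyl(dimethyl)silyl]oxy}methyl)-3-[(1S,6S)-3-(hydroxymethyl)-6-(propan-2-yl)cyclohex-2-en-1-yl]prop-2-enoate
Product: 40 (2E)-2-(hydroxymethyl)-3-[(1S,6S)-3-(hydroxymethyl)-6-(propan-2-yl)cyclohex-2-en-1-yl]prop-2-enoic acid
Conditions: Bu4NF, THF, 0 °C → rt; aq. NH4Cl
Reagents that add atoms: none
Why: Fluoride cleaves the silyl ether and, by attack at silicon with loss of ethene, the trimethylsilylethyl ester; the ester cannot be removed selectively, so both groups are taken off together.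

Step 29
Reactants: 40 (2E)-2-(hydroxymethyl)-3-[(1S,6S)-3-(hydroxymethyl)-6-(propan-2-yl)cyclohex-2-en-1-yl]prop-2-enoic acid
Product: 42 (2E)-2-({[tert-butyl(dimethyl)silyl]oxy}methyl)-3-[(1S,6S)-3-({[tert-butyl(dimethyl)silyl]oxy}methyl)-6-(propan-2-yl)cyclohex-2-en-1-yl]prop-2-enoic acid, via silyl ester 41 (not isolated)
Conditions: t-BuMe2SiCl (3.5 equiv), imidazole, DMF, rt; then K2CO3, MeOH/THF/H2O, 0 °C
Reagents that add atoms: tert-butyl(chloro)dimethylsilane, CC(C)(C)[Si](C)(C)Cl
Why: Exhaustive silylation followed by selective hydrolysis of the labile silyl ester, a standard way to obtain a silyl-protected hydroxy acid.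

**Part D. Union and deprotection**

Step 30
Reactants: 42 (2E)-2-({[tert-butyl(dimethyl)silyl]oxy}methyl)-3-[(1S,6S)-3-({[tert-butyl(dimethyl)silyl]oxy}methyl)-6-(propan-2-yl)cyclohex-2-en-1-yl]prop-2-enoic acid; 31 2-(trimethylsilyl)ethyl (5aR,6S,9R,9aS)-9-hydroxy-9-(hydroxymethyl)-1-oxo-6-(propan-2-yl)-1,3,5a,6,7,8,9,9a-octahydro-2-benzoxepine-4-carboxylate
Product: 44 2-(trimethylsilyl)ethyl (5aR,6S,9R,9aS)-9-({[(2E)-2-({[tert-butyl(dimethyl)silyl]oxy}methyl)-3-[(1S,6S)-3-({[tert-butyl(dimethyl)silyl]oxy}methyl)-6-(propan-2-yl)cyclohex-2-en-1-yl]prop-2-enoyl]oxy}methyl)-9-hydroxy-1-oxo-6-(propan-2-yl)-1,3,5a,6,7,8,9,9a-octahydro-2-benzoxepine-4-carboxylate, via mixed anhydride 43 (not isolated)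
Conditions: 42, 2,4,6-Cl3C6H2COCl, Et3N, THF, rt; then 31, DMAP, toluene, rt
Reagents that add atoms: none
Why: Yamaguchi esterification: the preformed mixed anhydride 43 acylates the primary C13–OH; the tertiary C4–OH is too hindered to compete and needs no protection.

Step 31
Reactants: 44 2-(trimethylsilyl)ethyl (5aR,6S,9R,9aS)-9-({[(2E)-2-({[tert-butyl(dimethyl)silyl]oxy}methyl)-3-[(1S,6S)-3-({[tert-butyl(dimethyl)silyl]oxy}methyl)-6-(propan-2-yl)cyclohex-2-en-1-yl]prop-2-enoyl]oxy}methyl)-9-hydroxy-1-oxo-6-(propan-2-yl)-1,3,5a,6,7,8,9,9a-octahydro-2-benzoxepine-4-carboxylate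
Product: 45 (5aR,6S,9R,9aS)-9-hydroxy-9-({[(2E)-2-(hydroxymethyl)-3-[(1S,6S)-3-(hydroxymethyl)-6-(propan-2-yl)cyclohex-2-en-1-yl]prop-2-enoyl]oxy}methyl)-1-oxo-6-(propan-2-yl)-1,3,5a,6,7,8,9,9a-octahydro-2-benzoxepine-4-carboxylic acid (CNP0361406.4)
Conditions: Bu4NF/AcOH (1:1), THF, 0 °C → rt
Reagents that add atoms: none
Why: Buffered fluoride removes both silyl ethers and the trimethylsilylethyl ester in one operation without hydrolytic or palladium-based conditions, which the three esters and the allylic lactone would not tolerate.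

## Compound list

1 | 2,2-dimethoxyacetaldehyde | COC(OC)C=O | starting material
2 | dimethyl malonate | COC(=O)CC(=O)OC | starting material
3 | dimethyl 2-(2,2-dimethoxyethylidene)propanedioate | COC(OC)C=C(C(=O)OC)C(=O)OC | intermediate
4 | 3-methylbutanal | CC(C)CC=O | starting material
5 | dimethyl 2-[(2S,3S)-3-formyl-1,1-dimethoxy-4-methylpentan-2-yl]propanedioate | COC(=O)C(C(=O)OC)[C@@H](C(OC)OC)[C@H](C(C)C)C=O | intermediate
6 | (2S,3S)-3-(dimethoxymethyl)-5-methoxy-4-(methoxycarbonyl)-5-oxo-2-(propan-2-yl)pentanoic acid | COC(=O)C(C(=O)OC)[C@@H](C(OC)OC)[C@H](C(C)C)C(=O)O | intermediate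
7 | dimethyl 2-[(2S,3S)-1,1-dimethoxy-3-[methoxy(methyl)carbamoyl]-4-methylpentan-2-yl]propanedioate | COC(=O)C(C(=O)OC)[C@@H](C(OC)OC)[C@H](C(C)C)C(=O)N(C)OC | intermediate
8 | methyl (3R,4S)-3-(dimethoxymethyl)-4-[methoxy(methyl)carbamoyl]-5-methylhexanoate | COC(=O)C[C@@H](C(OC)OC)[C@H](C(C)C)C(=O)N(C)OC | intermediate
9 | prop-2-yn-1-ol | C#CCO | starting material
10 | tri(propan-2-yl)(prop-2-yn-1-yloxy)silane | C#CCO[Si](C(C)C)(C(C)C)C(C)C | intermediate
11 | lithium acetylide of 10, {3-[tri(propan-2-yl)silyloxy]prop-1-yn-1-yl}lithium | [Li]C#CCO[Si](C(C)C)(C(C)C)C(C)C | intermediate (not isolated)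
12 | methyl (3R,4S)-3-(dimethoxymethyl)-5-oxo-4-(propan-2-yl)-8-{[tri(propan-2-yl)silyl]oxy}oct-6-ynoate | COC(=O)C[C@@H](C(OC)OC)[C@H](C(C)C)C(=O)C#CCO[Si](C(C)C)(C(C)C)C(C)C | intermediate
13 | methyl (3R,4S,6E)-3-(dimethoxymethyl)-7-[(4-methoxyphenyl)methoxy]-5-oxo-4-(propan-2-yl)-8-{[tri(propan-2-yl)silyl]oxy}oct-6-enoate | COC(=O)C[C@@H](C(OC)OC)[C@H](C(C)C)C(=O)/C=C(/OCc1ccc(OC)cc1)CO[Si](C(C)C)(C(C)C)C(C)C | intermediate
14 | methyl (3R,4S,5R,6E)-3-(dimethoxymethyl)-5-hydroxy-7-[(4-methoxyphenyl)methoxy]-4-(propan-2-yl)-8-{[tri(propan-2-yl)silyl]oxy}oct-6-enoate | COC(=O)C[C@@H](C(OC)OC)[C@H](C(C)C)[C@@H](O)/C=C(/OCc1ccc(OC)cc1)CO[Si](C(C)C)(C(C)C)C(C)C | intermediate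
15 | (4R,5S,6R)-4-(dimethoxymethyl)-6-[(1E)-2-[(4-methoxyphenyl)methoxy]-3-{[tri(propan-2-yl)silyl]oxy}prop-1-en-1-yl]-5-(propan-2-yl)oxan-2-one | O=C1C[C@@H](C(OC)OC)[C@H](C(C)C)[C@H](/C=C(/OCc2ccc(OC)cc2)CO[Si](C(C)C)(C(C)C)C(C)C)O1 | intermediate (precursor of the key step)
16 | trimethylsilyl ketene acetal of 15, (2R,3S,4S)-4-(dimethoxymethyl)-2-[(1E)-2-[(4-methoxyphenyl)methoxy]-3-{[tri(propan-2-yl)silyl]oxy}prop-1-en-1-yl]-3-(propan-2-yl)-6-[(trimethylsilyl)oxy]-3,4-dihydro-2H-pyran | C[Si](C)(C)OC1=C[C@@H](C(OC)OC)[C@H](C(C)C)[C@H](/C=C(/OCc2ccc(OC)cc2)CO[Si](C(C)C)(C(C)C)C(C)C)O1 | intermediate (not isolated)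
17 | trimethylsilyl (1S,2R,5R,6S)-6-(dimethoxymethyl)-2-[(4-methoxyphenyl)methoxy]-5-(propan-2-yl)-2-({[tri(propan-2-yl)silyl]oxy}methyl)cyclohex-3-ene-1-carboxylate | CC(C)[C@@H]1C=C[C@](OCc2ccc(OC)cc2)(CO[Si](C(C)C)(C(C)C)C(C)C)[C@@H](C(=O)O[Si](C)(C)C)[C@H]1C(OC)OC | intermediate (not isolated)
18 | (1S,2R,5R,6S)-6-(dimethoxymethyl)-2-[(4-methoxyphenyl)methoxy]-5-(propan-2-yl)-2-({[tri(propan-2-yl)silyl]oxy}methyl)cyclohex-3-ene-1-carboxylic acid | CC(C)[C@@H]1C=C[C@](OCc2ccc(OC)cc2)(CO[Si](C(C)C)(C(C)C)C(C)C)[C@@H](C(=O)O)[C@H]1C(OC)OC | intermediate (product of the key step)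
19 | (1S,2R,5S,6S)-6-(dimethoxymethyl)-2-[(4-methoxyphenyl)methoxy]-5-(propan-2-yl)-2-({[tri(propan-2-yl)silyl]oxy}methyl)cyclohexane-1-carboxylic acid | CC(C)[C@@H]1CC[C@](OCc2ccc(OC)cc2)(CO[Si](C(C)C)(C(C)C)C(C)C)[C@@H](C(=O)O)[C@H]1C(OC)OC | intermediate
20 | (1S,2R,5S,6S)-6-formyl-2-[(4-methoxyphenyl)methoxy]-5-(propan-2-yl)-2-({[tri(propan-2-yl)silyl]oxy}methyl)cyclohexane-1-carboxylic acid | CC(C)[C@@H]1CC[C@](OCc2ccc(OC)cc2)(CO[Si](C(C)C)(C(C)C)C(C)C)[C@@H](C(=O)O)[C@H]1C=O | intermediate
21 | 2-(diethoxyphosphoryl)acetic acid | CCOP(=O)(OCC)CC(=O)O | starting material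
22 | 2-(trimethylsilyl)ethanol | C[Si](C)(C)CCO | starting material
23 | 2-(trimethylsilyl)ethyl 2-(diethoxyphosphoryl)acetate | CCOP(=O)(OCC)CC(=O)OCC[Si](C)(C)C | intermediate
24 | 2-(trimethylsilyl)ethyl 2-(diethoxyphosphoryl)-3-hydroxypropanoate (racemic) | CCOP(=O)(OCC)C(CO)C(=O)OCC[Si](C)(C)C | intermediate
25 | 2-(trimethylsilyl)ethyl 3-{[tert-butyl(dimethyl)silyl]oxy}-2-(diethoxyphosphoryl)propanoate (racemic) | CCOP(=O)(OCC)C(CO[Si](C)(C)C(C)(C)C)C(=O)OCC[Si](C)(C)C | intermediate
26 | (1S,2R,5S,6R)-6-[(1E)-3-{[tert-butyl(dimethyl)silyl]oxy}-2-{[2-(trimethylsilyl)ethoxy]carbonyl}prop-1-en-1-yl]-2-[(4-methoxyphenyl)methoxy]-5-(propan-2-yl)-2-({[tri(propan-2-yl)silyl]oxy}methyl)cyclohexane-1-carboxylic acid | CC(C)[C@@H]1CC[C@](OCc2ccc(OC)cc2)(CO[Si](C(C)C)(C(C)C)C(C)C)[C@@H](C(=O)O)[C@H]1/C=C(/C(=O)OCC[Si](C)(C)C)CO[Si](C)(C)C(C)(C)C | intermediate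
27 | (1S,2R,5S,6R)-6-[(1E)-3-hydroxy-2-{[2-(trimethylsilyl)ethoxy]carbonyl}prop-1-en-1-yl]-2-[(4-methoxyphenyl)methoxy]-5-(propan-2-yl)-2-({[tri(propan-2-yl)silyl]oxy}methyl)cyclohexane-1-carboxylic acid | CC(C)[C@@H]1CC[C@](OCc2ccc(OC)cc2)(CO[Si](C(C)C)(C(C)C)C(C)C)[C@@H](C(=O)O)[C@H]1/C=C(/C(=O)OCC[Si](C)(C)C)CO | intermediate
28 | mixed anhydride of 27 with 2-methyl-6-nitrobenzoic acid | CC(C)[C@@H]1CC[C@](OCc2ccc(OC)cc2)(CO[Si](C(C)C)(C(C)C)C(C)C)[C@@H](C(=O)OC(=O)c2c(C)cccc2[N+](=O)[O-])[C@H]1/C=C(/C(=O)OCC[Si](C)(C)C)CO | intermediate (not isolated)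
29 | 2-(trimethylsilyl)ethyl (5aR,6S,9R,9aS)-9-[(4-methoxyphenyl)methoxy]-1-oxo-6-(propan-2-yl)-9-({[tri(propan-2-yl)silyl]oxy}methyl)-1,3,5a,6,7,8,9,9a-octahydro-2-benzoxepine-4-carboxylate | CC(C)[C@@H]1CC[C@](OCc3ccc(OC)cc3)(CO[Si](C(C)C)(C(C)C)C(C)C)[C@H]2C(=O)OCC(C(=O)OCC[Si](C)(C)C)=C[C@@H]12 | intermediate
30 | 2-(trimethylsilyl)ethyl (5aR,6S,9R,9aS)-9-hydroxy-1-oxo-6-(propan-2-yl)-9-({[tri(propan-2-yl)silyl]oxy}methyl)-1,3,5a,6,7,8,9,9a-octahydro-2-benzoxepine-4-carboxylate | CC(C)[C@@H]1CC[C@](O)(CO[Si](C(C)C)(C(C)C)C(C)C)[C@H]2C(=O)OCC(C(=O)OCC[Si](C)(C)C)=C[C@@H]12 | intermediate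
31 | 2-(trimethylsilyl)ethyl (5aR,6S,9R,9aS)-9-hydroxy-9-(hydroxymethyl)-1-oxo-6-(propan-2-yl)-1,3,5a,6,7,8,9,9a-octahydro-2-benzoxepine-4-carboxylate | CC(C)[C@@H]1CC[C@](O)(CO)[C@H]2C(=O)OCC(C(=O)OCC[Si](C)(C)C)=C[C@@H]12 | intermediate
32 | but-3-en-2-one | CC(=O)C=C | starting material
33 | (2S)-5-oxo-2-(propan-2-yl)hexanal | CC(C)[C@@H](C=O)CCC(C)=O | intermediate
34 | (4S)-4-(propan-2-yl)cyclohex-2-en-1-one | CC(C)[C@@H]1CCC(=O)C=C1 | intermediate
35 | bromomagnesium (3S,4S)-3-ethenyl-4-(propan-2-yl)cyclohex-1-en-1-olate | Br[Mg]OC1=C[C@@H](C=C)[C@H](C(C)C)CC1 | intermediate (not isolated)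
36 | (3S,4S)-3-ethenyl-4-(propan-2-yl)cyclohex-1-en-1-yl trifluoromethanesulfonate | C=C[C@@H]1C=C(OS(=O)(=O)C(F)(F)F)CC[C@H]1C(C)C | intermediate
37 | (3S,4S)-3-formyl-4-(propan-2-yl)cyclohex-1-en-1-yl trifluoromethanesulfonate | O=C[C@@H]1C=C(OS(=O)(=O)C(F)(F)F)CC[C@H]1C(C)C | intermediate
38 | 2-(trimethylsilyl)ethyl (2E)-2-({[tert-butyl(dimethyl)silyl]oxy}methyl)-3-[(1R,6S)-6-(propan-2-yl)-3-{[(trifluoromethyl)sulfonyl]oxy}cyclohex-2-en-1-yl]prop-2-enoate | C[Si](C)(C)CCOC(=O)/C(=C/[C@@H]1C=C(OS(=O)(=O)C(F)(F)F)CC[C@H]1C(C)C)CO[Si](C)(C)C(C)(C)C | intermediate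
39 | 2-(trimethylsilyl)ethyl (2E)-2-({[tert-butyl(dimethyl)silyl]oxy}methyl)-3-[(1S,6S)-3-(hydroxymethyl)-6-(propan-2-yl)cyclohex-2-en-1-yl]prop-2-enoate | C[Si](C)(C)CCOC(=O)/C(=C/[C@@H]1C=C(CO)CC[C@H]1C(C)C)CO[Si](C)(C)C(C)(C)C | intermediate
40 | (2E)-2-(hydroxymethyl)-3-[(1S,6S)-3-(hydroxymethyl)-6-(propan-2-yl)cyclohex-2-en-1-yl]prop-2-enoic acid | OC(=O)/C(=C/[C@@H]1C=C(CO)CC[C@H]1C(C)C)CO | intermediate
41 | tert-butyl(dimethyl)silyl ester of 42 | CC(C)(C)[Si](C)(C)OC(=O)/C(=C/[C@@H]1C=C(CO[Si](C)(C)C(C)(C)C)CC[C@H]1C(C)C)CO[Si](C)(C)C(C)(C)C | intermediate (not isolated)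
42 | (2E)-2-({[tert-butyl(dimethyl)silyl]oxy}methyl)-3-[(1S,6S)-3-({[tert-butyl(dimethyl)silyl]oxy}methyl)-6-(propan-2-yl)cyclohex-2-en-1-yl]prop-2-enoic acid | OC(=O)/C(=C/[C@@H]1C=C(CO[Si](C)(C)C(C)(C)C)CC[C@H]1C(C)C)CO[Si](C)(C)C(C)(C)C | intermediate
43 | mixed anhydride of 42 with 2,4,6-trichlorobenzoic acid | O=C(OC(=O)/C(=C/[C@@H]1C=C(CO[Si](C)(C)C(C)(C)C)CC[C@H]1C(C)C)CO[Si](C)(C)C(C)(C)C)c1c(Cl)cc(Cl)cc1Cl | intermediate (not isolated)
44 | 2-(trimethylsilyl)ethyl (5aR,6S,9R,9aS)-9-({[(2E)-2-({[tert-butyl(dimethyl)silyl]oxy}methyl)-3-[(1S,6S)-3-({[tert-butyl(dimethyl)silyl]oxy}methyl)-6-(propan-2-yl)cyclohex-2-en-1-yl]prop-2-enoyl]oxy}methyl)-9-hydroxy-1-oxo-6-(propan-2-yl)-1,3,5a,6,7,8,9,9a-octahydro-2-benzoxepine-4-carboxylate | CC(C)[C@@H]1CC[C@](O)(COC(=O)/C(=C/[C@@H]2C=C(CO[Si](C)(C)C(C)(C)C)CC[C@H]2C(C)C)CO[Si](C)(C)C(C)(C)C)[C@H]2C(=O)OCC(C(=O)OCC[Si](C)(C)C)=C[C@@H]12 | intermediate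
45 | (5aR,6S,9R,9aS)-9-hydroxy-9-({[(2E)-2-(hydroxymethyl)-3-[(1S,6S)-3-(hydroxymethyl)-6-(propan-2-yl)cyclohex-2-en-1-yl]prop-2-enoyl]oxy}methyl)-1-oxo-6-(propan-2-yl)-1,3,5a,6,7,8,9,9a-octahydro-2-benzoxepine-4-carboxylic acid | CC(C)[C@@H]1CC[C@](O)(COC(=O)/C(=C/[C@@H]2C=C(CO)CC[C@H]2C(C)C)CO)[C@H]2C(=O)OCC(C(=O)O)=C[C@@H]12 | target

## Step count and least certain steps

- Total: 31 steps.
- Longest linear sequence: 19 steps from 1 (steps 1–5, 7–13, 17–21, 30, 31).
- Side branches: the acyl half is 8 steps from 4 (steps 22–29), phosphonate 25 is 3 steps (14–16), and alkyne 10 is 1 step (6).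

**Step 11 (key step).** Bond formation to the fully substituted, donor-substituted C4 may be slow. Meanwhile the electron-rich allylic C2–O bond of the ketene acetal can ionise, which would lose the stereochemical information or fragment the molecule, and the trimethylsilyl acetal can C-silylate or hydrolyse. Fallback, from 15 back to 18: replace the one-pot low-temperature trap by a stepwise route through isolable intermediates. Compound 15 is enolised with KN(SiMe3)2 in THF/DMPU and trapped with t-BuMe2SiCl to the tert-butyldimethylsilyl ketene acetal of 15 F1, which is freed from salts and heated in toluene (80–110 °C) under neutral conditions. The resulting tert-butyldimethylsilyl ester of 18 F2 is cleaved with K2CO3 in MeOH/H2O to give 18.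

**Step 9.** Hydride delivery may show little facial discrimination, because both ketone substituents are large and the vinylogous ester is a poor electrophile. Fallback, from 13 back to 13/14: abandon reagent control for a separate-and-recycle loop. Luche reduction (NaBH4, CeCl3·7H2O, MeOH, −78 °C) gives 14 together with its C2 epimer, methyl (3R,4S,5S,6E)-3-(dimethoxymethyl)-5-hydroxy-7-[(4-methoxyphenyl)methoxy]-4-(propan-2-yl)-8-{[tri(propan-2-yl)silyl]oxy}oct-6-enoate F3. The epimers are separated on base-washed silica and F3 is returned to 13 with MnO2 in CH2Cl2. The lactone from any residual F3 would have an equatorial arm and should not rearrange in step 11, so small amounts are tolerated.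

**Step 19.** Acyl transfer from the hindered, axial C7 mixed anhydride may be slow. That gives time for epimerisation at C5 to the equatorial carboxyl and for attack of the nucleophilic catalyst on the acrylate. Fallback, from 27 to 29: invert the roles of the partners so that the carboxyl is never activated. Under Mitsunobu conditions (PPh3, diisopropyl azodicarboxylate, toluene, high dilution) the carboxylate displaces the activated primary allylic C8–OH; no new isolated compound is involved.

**Step 30.** The activated acid can lose its doubly allylic γ-proton (deconjugation or epimerisation at C1′). The neopentyl C13–OH acylates slowly, and DMAP can open the allylic lactone of ring B by conjugate displacement. Fallback, from 31 to 44: make the C13–O bond by alkylation of the carboxylate instead of acyl transfer. Selective sulfonylation of the primary hydroxyl of 31 (TsCl, pyridine) gives the C13 4-methylbenzenesulfonate of 31 F4. DBU closes it to the spiro-epoxide 2-(trimethylsilyl)ethyl (5aR,6S,9R,9aS)-1-oxo-6-(propan-2-yl)-1,3,5a,6,7,8,9a-heptahydrospiro[2-benzoxepine-9,2′-oxirane]-4-carboxylate F5. The caesium salt of 42 (Cs2CO3, DMF, 60 °C) then opens F5 at its CH2 group to give 44 with retention at C4.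

**Step 31.** Alkoxides formed under fluoride can cause acyl migration, conjugate opening of ring B or epimerisation at C5, and cleavage of the trimethylsilylethyl ester may lag behind that of the ethers. Fallback, from 44 to 45: separate the two events. HF·pyridine in THF/pyridine removes only the two silyl ethers under mildly acidic conditions to give the diol ester, the 2-(trimethylsilyl)ethyl ester of 45 F6. The ester is then cleaved with anhydrous tris(dimethylamino)sulfonium difluorotrimethylsilicate in DMF at 0 °C.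

## Further compounds

F1 | step 11 | tert-butyldimethylsilyl ketene acetal of 15 | CC(C)(C)[Si](C)(C)OC1=C[C@@H](C(OC)OC)[C@H](C(C)C)[C@H](/C=C(/OCc2ccc(OC)cc2)CO[Si](C(C)C)(C(C)C)C(C)C)O1
F2 | step 11 | tert-butyldimethylsilyl ester of 18 | CC(C)[C@@H]1C=C[C@](OCc2ccc(OC)cc2)(CO[Si](C(C)C)(C(C)C)C(C)C)[C@@H](C(=O)O[Si](C)(C)C(C)(C)C)[C@H]1C(OC)OC
F3 | step 9 | methyl (3R,4S,5S,6E)-3-(dimethoxymethyl)-5-hydroxy-7-[(4-methoxyphenyl)methoxy]-4-(propan-2-yl)-8-{[tri(propan-2-yl)silyl]oxy}oct-6-enoate | COC(=O)C[C@@H](C(OC)OC)[C@H](C(C)C)[C@H](O)/C=C(/OCc1ccc(OC)cc1)CO[Si](C(C)C)(C(C)C)C(C)C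
F0 | step 19 | none | none
F4 | step 30 | C13 4-methylbenzenesulfonate of 31 | CC(C)[C@@H]1CC[C@](O)(COS(=O)(=O)c3ccc(C)cc3)[C@H]2C(=O)OCC(C(=O)OCC[Si](C)(C)C)=C[C@@H]12
F5 | step 30 | 2-(trimethylsilyl)ethyl (5aR,6S,9R,9aS)-1-oxo-6-(propan-2-yl)-1,3,5a,6,7,8,9a-heptahydrospiro[2-benzoxepine-9,2′-oxirane]-4-carboxylate | CC(C)[C@@H]1CC[C@]2(CO2)[C@H]3C(=O)OCC(C(=O)OCC[Si](C)(C)C)=C[C@@H]13
F6 | step 31 | 2-(trimethylsilyl)ethyl ester of 45 | CC(C)[C@@H]1CC[C@](O)(COC(=O)/C(=C/[C@@H]2C=C(CO)CC[C@H]2C(C)C)CO)[C@H]2C(=O)OCC(C(=O)OCC[Si](C)(C)C)=C[C@@H]12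
A1 | alternative 1 | cis-fused 8-methylidene-5-(propan-2-yl)bicyclo[4.2.0]octan-2-one (isopropyl trans to the cyclobutane) | CC(C)[C@@H]1CCC(=O)[C@H]2C(=C)C[C@@H]12
A2 | alternative 1 | spiro-epoxide of A1 (CH2 trans, oxygen cis to the C5–C7 bond) | CC(C)[C@@H]1CC[C@]3(CO3)[C@H]2C(=C)C[C@@H]12
A3 | alternative 2 | 2-{[2-(trimethylsilyl)ethoxy]carbonyl}prop-2-en-1-yl ester of the C6-vinyl spiro-epoxy cyclohexanecarboxylic acid | CC(C)[C@@H]1CC[C@]2(CO2)[C@@H](C(=O)OCC(=C)C(=O)OCC[Si](C)(C)C)[C@H]1C=C
A4 | alternative 2 | bicyclic oxepinone lactone with spiro-epoxide and trimethylsilylethyl ester | CC(C)[C@@H]1CC[C@]2(CO2)[C@H]3C(=O)OCC(C(=O)OCC[Si](C)(C)C)=C[C@@H]13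
A5 | alternative 3 | 6-({[tert-butyl(dimethyl)silyl]oxy}methyl)-2-methylidene-5-(propan-2-yl)cyclohexane-1-carboxylic acid | CC(C)[C@@H]1CCC(=C)[C@@H](C(=O)O)[C@H]1CO[Si](C)(C)C(C)(C)C
A6 | alternative 3 | cis-fused β-lactone with iodomethyl group on C4 | CC(C)[C@@H]1CC[C@@]2(CI)OC(=O)[C@H]2[C@H]1CO[Si](C)(C)C(C)(C)C
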